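The earlier runs and the new flask are simulated for an exercise, noise included.

3 questions stand on one flask, the blue run carried on to 25 min: how much product there is, which change gains most, and what beta gives.

| flask | substrate | gas | free catalyst | remark | time |
|---|---|---|---|---|---|
| blue | 0.80 M | 26 mM (held) | 0.2 mol% | the very flask that is asked about, followed so far |  |
| flask | 0.80 M | 26 mM (held) | 0.2 mol% |  | 25 min |

blue run (percent of the substrate charged)

| time / min | product / % |
|---|---|
| 0.417 | 1.6 |
| 1.00 | 3.1 |
| 2.00 | 7.7 |
| 3.00 | 9.5 |
| 5.00 | 16.0 |

(each reading ± 0.5 percentage points)

- how much product there is at 25 min, in percent of the substrate charged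
- the change that raises the amount of product at 25 min, in percent of the substrate charged most ("none" if none brings more than 2 percentage points) (beta / gamma / delta / none)
- amount of product at 25 min, in percent of the substrate charged, after beta

- beta: doubling the transfer coefficient of the gas, all else as stated
- gamma: doubling the saturation concentration of gas, all else as stated
- delta: doubling the amount of free catalyst, all else as stated

- what was read earlier has a scatter of 0.5 percentage points, one standard deviation
- at the start none of the gas is in solution

My rule of thumb is the straight line through the last blue reading: 16.0% at 5.00 min is 0.0320 min⁻¹ of the charge, which puts the flask at 80.0%. The border shows in a ratio: the last blue reading leaves 84.0% of the substrate, and that line needs 20.0%, which is 4.20 times less. The blue readings also seem to bend, from 0.0385 min⁻¹ up to 2.00 min to 0.0277 min⁻¹ after it, so the later rate as read is lower than the early one, though both carry the scatter of the readings.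

So I put the first answer back and let the rate follow substrate. The mean substrate is then 60.0% of the charge against 92.0% during the readings, which gives 52.2%; one more round gives 64.3%. A rate that follows substrate makes a pseudo-first-order curve, described by one quantity: the logarithm of substrate charged over substrate left, divided by time and by the c(free catalyst) charged. This catalyst-specific rate constant reads 21.8 M⁻¹ min⁻¹ from the blue run. It gives me 58.2% for the flask, and delta 82.5%, so delta is my choice. The first blue reading, 1.6% at 0.417 min, already reads 0.0384 min⁻¹, higher than the straight line, so I read no lag from the gas-free start and for beta I keep 58.2%. The blue run held the gas at one level, so gamma stays unread.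

The forecast gives 72%, gamma and 86%, holding that “Doubling gas saturation speeds the process whether transfer or chemistry limits it”.

The flask gives 45.9%; the best change is delta, with 17 percentage points gained, and beta gives 45.9%.

    substrate + free catalyst → catalyst intermediate A (k = 110 M⁻¹ min⁻¹)
    reagent + catalyst intermediate A ⇌ catalyst intermediate B (K = 160 M⁻¹, k = 4480 M⁻¹ min⁻¹)
    catalyst intermediate B ⇌ released group + catalyst intermediate C (K = 0.160 M, k = 68.4 min⁻¹)
    catalyst intermediate C ⇌ free catalyst + product (K = 0.260 M, k = 77.4 min⁻¹)
    gas ⇌ reagent, rate k5*(csat - [reagent]) (kL = 230 min⁻¹)

Put back, the flask's result gives a constant of 15.3 M⁻¹ min⁻¹, lower than the blue reading, while its free catalyst goes from 19.4% at 2.50 min to 9.94% at 25.0 min, in percent of the catalyst charged. The neighbour flask charged with 0.08 mol% reckons at 29.4% from the blue constant and gives 26.5%. Its own constant is 19.2 M⁻¹ min⁻¹, higher than the flask's, and its free catalyst stands at 14.1% of its own charge at 25.0 min.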